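**Plan**

1. Labels: ring A = 3-hydroxy-4-methoxybenzyl ring, ring B = aryl on the oxolane, ring C = aryl on the tetralin, ring D = benzo ring of the tetralin; in each half C7 = ArCH, C8 = CH(C9H2OH), C8' = C(OH)(C9'H2O), C7' = ArCH2.
2. Cuts: the ring B–ring C biaryl bond (Suzuki); in the tetralin half the ring bond C7–C8, then the C7–ring D bond (Friedel–Crafts benzylation); in the oxolane half the C7–O bond (cyclodehydration) and C7–C8 (aldol).
3. Both halves then come from one building-block type, a dimethyl (S)-2-(arylmethyl)malate (C9'–C8'(OH)(C7'H2Ar)–C8H2–C9), made twice from (S)-malic acid by dioxolanone alkylation.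
4. Forward: oxolane half by dianion aldol, ester reduction and acid closure of the oxolane; tetralin half by benzylation of ring D, closure of the cyclohexane ring at C7–C8, ester reduction; Suzuki union; hydrogenolysis of three benzyl ethers.
5. Enabling feature: ring C carries its OH para to C7, flanked by OMe and Br (the later biaryl position), so the ring C–C7H2–ring D diarylmethane can be oxidised to a p-quinone methide electrophilic at C7; C8 is α to the C9 ester and β to the C8' oxygen (a Fráter–Seebach dianion) and ring D holds it within 6-exo reach; the two esters are the helpers, later reduced to the CH2OH groups.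
6. Stereochemistry: C8' of both halves from (S)-malic acid (retention); C8 from the lithium chelate plus tether (tetralin) or Fráter–Seebach face selection (oxolane half); C7 from a chair transition state (tetralin) or reversible trans-selective closure (oxolane).

Key step: step 15

Remark: 11 and 12 are carried as mixtures of epimers at C7 (reset in step 8) and quinone methide 22 as an E/Z mixture (the geometry vanishes on rearomatisation), so their SMILES leave these elements open.

**Route**

Step 1
Reactants: 1 (S)-malic acid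
Product: 2 [(2S,4S)-2-tert-butyl-5-oxo-1,3-dioxolan-4-yl]acetic acid (cis)
Conditions: pivalaldehyde, p-TsOH·H2O (cat.), H2SO4 (cat.), pentane, reflux (Dean–Stark); recrystallisation
Reagents that add atoms: pivalaldehyde CC(C)(C)C=O
Why: Acetalisation of the α-hydroxy acid unit gives the cis-dioxolanone, whose new acetal centre (S, cis to the side chain, purified by crystallisation) stores the chirality for the alkylation (self-regeneration of stereocentres).

Step 2
Reactants: 3 [3-(benzyloxy)-4-methoxyphenyl]methanol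
Product: 4 2-(benzyloxy)-4-(bromomethyl)-1-methoxybenzene
Conditions: PBr3, CH2Cl2, 0 °C
Reagents that add atoms: phosphorus tribromide BrP(Br)Br
Why: Standard conversion of an electron-rich benzylic alcohol into the bromide.

Step 3
Reactants: 2 dioxolanone acid; 4 benzylic bromide
Product: 6 {(2S,4S)-4-[3-(benzyloxy)-4-methoxybenzyl]-2-tert-butyl-5-oxo-1,3-dioxolan-4-yl}acetic acid, via dilithium enolate 5 (not isolated)
Conditions: LiN(SiMe3)2 (2.1 equiv), THF, −78 °C; then 4, −78 → −30 °C; aq. HCl work-up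
Reagents that add atoms: none
Why: Dioxolanone enolate alkylation (self-regeneration of stereocentres) should occur anti to the tert-butyl group, so the benzyl group replaces H with retention and sets the S quaternary carbinol centre C8' of the oxolane half.

Step 4
Reactants: 6 alkylated dioxolanone acid
Product: 7 dimethyl (2S)-2-[3-(benzyloxy)-4-methoxybenzyl]-2-hydroxybutanedioate
Conditions: HCl (1.25 M in MeOH), reflux
Reagents that add atoms: methanol CO
Why: Acid-catalysed methanolysis opens the dioxolanone and Fischer-esterifies the side-chain acid without touching the quaternary centre.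

Step 5
Reactants: 8 5-bromovanillin
Product: 9 4-(benzyloxy)-3-bromo-5-methoxybenzaldehyde
Conditions: BnBr, K2CO3, DMF, 60 °C
Reagents that add atoms: benzyl bromide BrCc1ccccc1
Why: Williamson etherification of the phenol.

Step 6
Reactants: 7 malate of ring A; 9 aldehyde of ring B
Product: 11 dimethyl (2S,3R)-2-[3-(benzyloxy)-4-methoxybenzyl]-3-{[4-(benzyloxy)-3-bromo-5-methoxyphenyl](hydroxy)methyl}-2-hydroxybutanedioate (C7 epimers), via dilithium alkoxide enolate 10 (not isolated)
Conditions: LiN(SiMe3)2 (2.2 equiv), THF, −78 → −30 °C; then 9 (1.2 equiv), −78 °C; AcOH quench at −78 °C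
Reagents that add atoms: none
Why: Fráter–Seebach aldol in which the lithium-chelated dianion should be attacked on the face anti to the C9' ester (the sense of malate dianion alkylation, with benzyl in the place of H), which sets C8 (R).

Step 7
Reactants: 11 aldol adduct
Product: 12 (2S,3R)-2-[3-(benzyloxy)-4-methoxybenzyl]-3-{[4-(benzyloxy)-3-bromo-5-methoxyphenyl](hydroxy)methyl}butane-1,2,4-triol (C7 epimers)
Conditions: LiBH4, THF/MeOH, 0 °C → rt
Reagents that add atoms: none
Why: Hydroxyl-assisted borohydride reduction of both methyl esters (any lactonised adduct gives the same tetraol) that leaves the aryl bromide intact.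

Step 8
Reactants: 12 tetraol
Product: 13 (3S,4R,5S)-5-[4-(benzyloxy)-3-bromo-5-methoxyphenyl]-3-[3-(benzyloxy)-4-methoxybenzyl]-4-(hydroxymethyl)oxolan-3-ol
Conditions: CSA (10 mol %), CH2Cl2, 0 °C → rt
Reagents that add atoms: none
Why: Acid-catalysed cyclodehydration in which the p-alkoxybenzylic cation at C7 is trapped 5-exo by the C9' hydroxyl, and the reversible closure should converge both C7 epimers on the 7,8-trans oxolane (S at C7).

Step 9
Reactants: 13 oxolane aryl bromide
Product: 14 (3S,4R,5S)-5-[4-(benzyloxy)-3-methoxy-5-(4,4,5,5-tetramethyl-1,3,2-dioxaborolan-2-yl)phenyl]-3-[3-(benzyloxy)-4-methoxybenzyl]-4-(hydroxymethyl)oxolan-3-ol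
Conditions: B2pin2, Pd(dppf)Cl2 (5 mol %), KOAc, 1,4-dioxane, 90 °C
Reagents that add atoms: bis(pinacolato)diboron CC1(C)OB(OC1(C)C)B1OC(C)(C)C(C)(C)O1
Why: Miyaura borylation of the aryl bromide, which tolerates the free hydroxyl groups.

Step 10
Reactants: 15 [4-(benzyloxy)-3-methoxyphenyl]methanol
Product: 16 1-(benzyloxy)-4-(bromomethyl)-2-methoxybenzene
Conditions: PBr3, CH2Cl2, 0 °C
Reagents that add atoms: phosphorus tribromide BrP(Br)Br
Why: Standard conversion of an electron-rich benzylic alcohol into the bromide.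

Step 11
Reactants: 2 dioxolanone acid; 16 benzylic bromide
Product: 18 {(2S,4S)-4-[4-(benzyloxy)-3-methoxybenzyl]-2-tert-butyl-5-oxo-1,3-dioxolan-4-yl}acetic acid, via disodium enolate 17 (not isolated)
Conditions: NaN(SiMe3)2 (2.1 equiv), THF, −78 °C; then 16, −78 → −50 °C; aq. HCl work-up
Reagents that add atoms: none
Why: Dioxolanone enolate alkylation (self-regeneration of stereocentres), run here through the more reactive disodium carboxylate/enolate so that the benzylation can be completed at low temperature, should occur anti to the tert-butyl group and so set the S carbinol centre C8' of the tetralin half with retention.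

Step 12
Reactants: 18 alkylated dioxolanone acid
Product: 19 dimethyl (2S)-2-[4-(benzyloxy)-3-methoxybenzyl]-2-hydroxybutanedioate
Conditions: HCl (1.25 M in MeOH), reflux
Reagents that add atoms: methanol CO
Why: Acid-catalysed methanolysis of the dioxolanone with Fischer esterification of the side-chain acid.

Step 13
Reactants: 8 5-bromovanillin
Product: 20 2-bromo-4-(hydroxymethyl)-6-methoxyphenol
Conditions: NaBH4, MeOH, 0 °C
Reagents that add atoms: none
Why: Borohydride reduction of the aldehyde to the p-hydroxybenzylic alcohol.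

Step 14
Reactants: 19 malate of ring D; 20 p-hydroxybenzylic alcohol of ring C
Product: 21 dimethyl (2S)-2-[4-(benzyloxy)-2-(3-bromo-4-hydroxy-5-methoxybenzyl)-5-methoxybenzyl]-2-hydroxybutanedioate
Conditions: p-TsOH·H2O (10 mol %), HFIP, rt, slow addition of 20
Reagents that add atoms: none
Why: Friedel–Crafts benzylation in which the p-hydroxybenzylic cation from 20 should attack ring D at the position para to its methoxy group and ortho to the CH2 arm, the bromine of 20 damping its self-condensation.

Step 15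
Reactants: 21 diarylmethane phenol
Product: 24 dimethyl (1S,2R,3S)-7-(benzyloxy)-1-(3-bromo-4-hydroxy-5-methoxyphenyl)-3-hydroxy-6-methoxy-1,2,3,4-tetrahydronaphthalene-2,3-dicarboxylate, via quinone methide 22 (not isolated), via dilithium alkoxide enolate 23 (not isolated)
Conditions: Ag2O (3 equiv), CH2Cl2, rt, dark; filter, exchange to THF; add to LiN(SiMe3)2 (2.3 equiv), THF, −78 → −30 °C; AcOH quench
Reagents that add atoms: none
Why: Ag2O dehydrogenates the 2-bromo-6-methoxy-4-benzylphenol of ring C to the p-quinone methide 22, and double deprotonation gives the alkoxide/ester enolate 23, whose C8 adds to C7 in a 1,6-conjugate addition that rearomatises ring C; the closest known reaction types are quinone-methide-initiated cyclisations of Ag2O-generated p-quinone methides with tethered carbon nucleophiles and the Fráter–Seebach alkylation of β-hydroxy ester dianions. The cyclohexane ring (C7, C8, C8', C7' and two ring D carbons) closes in a 6-exo-trig mode, the C7=C bond lying outside the new ring. C8 is controlled by the six-membered lithium chelate between the C8' alkoxide and the enolate oxygen together with the C7'–ring D tether, which delivers C7 to the enolate face syn to C7' and anti to the C9' ester, so that the C9 ester ends cis to the C8' oxygen. C7 is controlled by a chair-like transition state with the quinoid ring pseudo-equatorial and the methide hydrogen turned toward the ortho CH2 (least allylic strain), which places the aryl group trans to the C9 ester; C8 remains epimerisable and the all-equatorial product is also the thermodynamic one. The step needs C- over O-alkylation: addition of the tertiary alkoxide to C7 would give an isochroman but is reversible from the phenoxide, whereas C–C bond formation is not, and enolisation is possible only at C8 because C8' is quaternary.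

Step 16
Reactants: 24 tetralin diester
Product: 25 (1S,2S,3S)-7-(benzyloxy)-1-(3-bromo-4-hydroxy-5-methoxyphenyl)-2,3-bis(hydroxymethyl)-6-methoxy-1,2,3,4-tetrahydronaphthalen-3-ol (C1 = aryl-bearing carbon)
Conditions: LiBH4, THF/MeOH, 0 °C → rt
Reagents that add atoms: none
Why: Hydroxyl-assisted borohydride reduction turns both activating esters into the CH2OH groups of the target without touching the aryl bromide or the stereocentres.

Step 17
Reactants: 14 oxolane boronate; 25 tetralin bromophenol
Product: 26 tri-O-benzyl ether of the target (benzyl on the OH of rings A, B and D; ring C OH free)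
Conditions: Pd(OAc)2 (5 mol %), SPhos (10 mol %), K3PO4, 1,4-dioxane/H2O (4:1), 80 °C
Reagents that add atoms: none
Why: Suzuki–Miyaura coupling of an ortho-alkoxy arylboronate with an ortho-bromophenol forms the 2,2'-dioxygenated biaryl bond between rings B and C under conditions that leave all stereocentres untouched.

Step 18
Reactants: 26 tribenzyl ether
Product: 27 CNP0252244.1 (target)
Conditions: H2 (1 atm), Pd/C (10 wt %), EtOAc/MeOH, rt, stopped at full debenzylation
Reagents that add atoms: none
Why: Hydrogenolysis of the three aryl benzyl ethers, which should be much faster than cleavage of the oxolane benzylic C–O bond under neutral conditions.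

**Compound list**

1 | (S)-malic acid | OC(=O)C[C@H](O)C(=O)O | starting material
2 | [(2S,4S)-2-tert-butyl-5-oxo-1,3-dioxolan-4-yl]acetic acid | OC(=O)C[C@@H]1O[C@H](C(C)(C)C)OC1=O | intermediate
3 | [3-(benzyloxy)-4-methoxyphenyl]methanol | COc1ccc(CO)cc1OCc1ccccc1 | starting material
4 | 2-(benzyloxy)-4-(bromomethyl)-1-methoxybenzene | COc1ccc(CBr)cc1OCc1ccccc1 | intermediate
5 | dilithium enolate of 2 (carboxylate and dioxolanone enolate) | [Li+].[Li+].[O-]C(=O)CC1=C([O-])O[C@@H](C(C)(C)C)O1 | intermediate (not isolated)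
6 | {(2S,4S)-4-[3-(benzyloxy)-4-methoxybenzyl]-2-tert-butyl-5-oxo-1,3-dioxolan-4-yl}acetic acid | OC(=O)C[C@]1(Cc2ccc(OC)c(OCc3ccccc3)c2)O[C@H](C(C)(C)C)OC1=O | intermediate
7 | dimethyl (2S)-2-[3-(benzyloxy)-4-methoxybenzyl]-2-hydroxybutanedioate | COC(=O)C[C@@](O)(Cc1ccc(OC)c(OCc2ccccc2)c1)C(=O)OC | intermediate
8 | 5-bromovanillin | COc1cc(C=O)cc(Br)c1O | starting material
9 | 4-(benzyloxy)-3-bromo-5-methoxybenzaldehyde | COc1cc(C=O)cc(Br)c1OCc1ccccc1 | intermediate
10 | dilithium alkoxide enolate of 7 | [Li+].[Li+].COC([O-])=C[C@@]([O-])(Cc1ccc(OC)c(OCc2ccccc2)c1)C(=O)OC | intermediate (not isolated)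
11 | dimethyl (2S,3R)-2-[3-(benzyloxy)-4-methoxybenzyl]-3-{[4-(benzyloxy)-3-bromo-5-methoxyphenyl](hydroxy)methyl}-2-hydroxybutanedioate (C7 epimers) | COC(=O)[C@H](C(O)c1cc(OC)c(OCc2ccccc2)c(Br)c1)[C@@](O)(Cc1ccc(OC)c(OCc2ccccc2)c1)C(=O)OC | intermediate
12 | (2S,3R)-2-[3-(benzyloxy)-4-methoxybenzyl]-3-{[4-(benzyloxy)-3-bromo-5-methoxyphenyl](hydroxy)methyl}butane-1,2,4-triol (C7 epimers) | OC[C@H](C(O)c1cc(OC)c(OCc2ccccc2)c(Br)c1)[C@@](O)(Cc1ccc(OC)c(OCc2ccccc2)c1)CO | intermediate
13 | (3S,4R,5S)-5-[4-(benzyloxy)-3-bromo-5-methoxyphenyl]-3-[3-(benzyloxy)-4-methoxybenzyl]-4-(hydroxymethyl)oxolan-3-ol | COc1ccc(C[C@@]2(O)CO[C@H](c3cc(OC)c(OCc4ccccc4)c(Br)c3)[C@H]2CO)cc1OCc1ccccc1 | intermediate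
14 | pinacol boronate of 13 (boron in place of bromine) | COc1ccc(C[C@@]2(O)CO[C@H](c3cc(OC)c(OCc4ccccc4)c(B4OC(C)(C)C(C)(C)O4)c3)[C@H]2CO)cc1OCc1ccccc1 | intermediate
15 | [4-(benzyloxy)-3-methoxyphenyl]methanol | COc1cc(CO)ccc1OCc1ccccc1 | starting material
16 | 1-(benzyloxy)-4-(bromomethyl)-2-methoxybenzene | COc1cc(CBr)ccc1OCc1ccccc1 | intermediate
17 | disodium enolate of 2 (carboxylate and dioxolanone enolate) | [Na+].[Na+].[O-]C(=O)CC1=C([O-])O[C@@H](C(C)(C)C)O1 | intermediate (not isolated)
18 | {(2S,4S)-4-[4-(benzyloxy)-3-methoxybenzyl]-2-tert-butyl-5-oxo-1,3-dioxolan-4-yl}acetic acid | OC(=O)C[C@]1(Cc2ccc(OCc3ccccc3)c(OC)c2)O[C@H](C(C)(C)C)OC1=O | intermediate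
19 | dimethyl (2S)-2-[4-(benzyloxy)-3-methoxybenzyl]-2-hydroxybutanedioate | COC(=O)C[C@@](O)(Cc1ccc(OCc2ccccc2)c(OC)c1)C(=O)OC | intermediate
20 | 2-bromo-4-(hydroxymethyl)-6-methoxyphenol | COc1cc(CO)cc(Br)c1O | intermediate
21 | dimethyl (2S)-2-[4-(benzyloxy)-2-(3-bromo-4-hydroxy-5-methoxybenzyl)-5-methoxybenzyl]-2-hydroxybutanedioate | COC(=O)C[C@@](O)(Cc1cc(OC)c(OCc2ccccc2)cc1Cc1cc(OC)c(O)c(Br)c1)C(=O)OC | intermediate
22 | p-quinone methide of 21 (E/Z mixture) | COC(=O)C[C@@](O)(Cc1cc(OC)c(OCc2ccccc2)cc1C=C1C=C(OC)C(=O)C(Br)=C1)C(=O)OC | intermediate (not isolated)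
23 | dilithium alkoxide enolate of 22 | [Li+].[Li+].COC([O-])=C[C@@]([O-])(Cc1cc(OC)c(OCc2ccccc2)cc1C=C1C=C(OC)C(=O)C(Br)=C1)C(=O)OC | intermediate (not isolated)
24 | dimethyl (1S,2R,3S)-7-(benzyloxy)-1-(3-bromo-4-hydroxy-5-methoxyphenyl)-3-hydroxy-6-methoxy-1,2,3,4-tetrahydronaphthalene-2,3-dicarboxylate | COc1cc([C@H]2c3cc(OCc4ccccc4)c(OC)cc3C[C@@](O)(C(=O)OC)[C@@H]2C(=O)OC)cc(Br)c1O | intermediate
25 | (1S,2S,3S)-7-(benzyloxy)-1-(3-bromo-4-hydroxy-5-methoxyphenyl)-2,3-bis(hydroxymethyl)-6-methoxy-1,2,3,4-tetrahydronaphthalen-3-ol | COc1cc([C@H]2c3cc(OCc4ccccc4)c(OC)cc3C[C@@](O)(CO)[C@@H]2CO)cc(Br)c1O | intermediate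
26 | tri-O-benzyl ether of the target (rings A, B and D) | COc1ccc(C[C@@]2(O)CO[C@H](c3cc(OC)c(OCc4ccccc4)c(-c4cc([C@H]5c6cc(OCc7ccccc7)c(OC)cc6C[C@@](O)(CO)[C@@H]5CO)cc(OC)c4O)c3)[C@H]2CO)cc1OCc1ccccc1 | intermediate
27 | CNP0252244.1 | COc1ccc(C[C@@]2(O)CO[C@H](c3cc(OC)c(O)c(-c4cc([C@H]5c6cc(O)c(OC)cc6C[C@@](O)(CO)[C@@H]5CO)cc(OC)c4O)c3)[C@H]2CO)cc1O | target

**Step count**

Total steps: 18. Longest linear sequence: 9 (steps 1, 3, 4, 6, 7, 8, 9, 17, 18).

**Steps most likely to fail**

1. Step 15. The tertiary alkoxide may add to C7 first, and the resulting β-alkoxy ester enolate may then eliminate. The quinone methide may also dimerise before the base is added, and the two faces of C7 may be poorly distinguished. The fallback gives up the anionic closure and closes the same ring from the other side by the known acid-induced Friedel–Crafts isomerisation of olivil-type precursors to aryltetralins. It sets out from 19 and 9: a Fráter–Seebach aldol of 19 with 9 (LiN(SiMe3)2, THF, −78 °C) gives the aldol adduct F1; LiBH4 reduces it to the tetraol F2; TFA in CH2Cl2 (0 °C → rt) ionises C7, and ring D attacks para to its methoxy group to give the 7,8-trans aryltetralin bromide F3. Suzuki coupling of F3 with 14 (Pd(OAc)2, SPhos, K3PO4) gives the tetrabenzyl ether F4, and hydrogenolysis (H2, Pd/C) comes back to the route at 27.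

2. Step 6. Retro-aldol and lactonisation of the aldolate may erode the yield, and the aldehyde may discriminate the two enolate faces less well than an alkyl halide. The fallback replaces the aldol by dianion benzylation and makes the C7–O bond by oxidative quinone methide cyclisation. It sets out from 7 (as its dianion 10) and 8: 8 is acylated (PivCl, Et3N) to the aryl pivalate aldehyde F5, reduced (NaBH4) to the benzylic alcohol F6 and brominated (PBr3) to the benzylic bromide F7. Dianion 10 is alkylated with F7 to the (2S,3R)-3-benzylated malate F8, and LiAlH4 (THF, 0 °C) reduces both esters and removes the pivalate to give the phenolic triol F9. Ag2O (CH2Cl2, rt) oxidises the now free p-hydroxybenzyl unit of ring B to the quinone methide F10, which is trapped 5-exo by the C9' hydroxyl to the oxolane phenol F11. Benzylation (BnBr, K2CO3, DMF) comes back to the route at 13.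

3. Step 14. The benzylic cation may alkylate its own ring (oligomerisation) or other positions of ring D. The fallback builds the diarylmethane by cross-coupling. It sets out from 19: bromination para to the ring D methoxy group (NBS, MeCN) gives the aryl bromide F12, and Miyaura borylation (B2pin2, Pd(dppf)Cl2, KOAc) gives the boronate F13. F13 is coupled at the benzylic carbon of bromide F7 (made from 8 via F5 and F6 as above; Pd(PPh3)4, K2CO3, THF/H2O, 50 °C, where the benzylic C–Br bond should react before the hindered aryl C–Br bond) to the diarylmethane pivalate F14. Methanolysis of the aryl pivalate (K2CO3, MeOH) comes back to the route at 21.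

Further compounds

F1 | step 15 | dimethyl (2S,3R)-2-[4-(benzyloxy)-3-methoxybenzyl]-3-{[4-(benzyloxy)-3-bromo-5-methoxyphenyl](hydroxy)methyl}-2-hydroxybutanedioate (C7 epimers) | COC(=O)[C@H](C(O)c1cc(OC)c(OCc2ccccc2)c(Br)c1)[C@@](O)(Cc1ccc(OCc2ccccc2)c(OC)c1)C(=O)OC
F2 | step 15 | (2S,3R)-2-[4-(benzyloxy)-3-methoxybenzyl]-3-{[4-(benzyloxy)-3-bromo-5-methoxyphenyl](hydroxy)methyl}butane-1,2,4-triol (C7 epimers) | OC[C@H](C(O)c1cc(OC)c(OCc2ccccc2)c(Br)c1)[C@@](O)(Cc1ccc(OCc2ccccc2)c(OC)c1)CO
F3 | step 15 | O-benzyl ether of 25 at the ring C phenol | COc1cc([C@H]2c3cc(OCc4ccccc4)c(OC)cc3C[C@@](O)(CO)[C@@H]2CO)cc(Br)c1OCc1ccccc1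
F4 | step 15 | tetra-O-benzyl ether of the target | COc1ccc(C[C@@]2(O)CO[C@H](c3cc(OC)c(OCc4ccccc4)c(-c4cc([C@H]5c6cc(OCc7ccccc7)c(OC)cc6C[C@@](O)(CO)[C@@H]5CO)cc(OC)c4OCc4ccccc4)c3)[C@H]2CO)cc1OCc1ccccc1
F5 | step 6 | 2-bromo-4-formyl-6-methoxyphenyl pivalate | COc1cc(C=O)cc(Br)c1OC(=O)C(C)(C)C
F6 | step 6 | 2-bromo-4-(hydroxymethyl)-6-methoxyphenyl pivalate | COc1cc(CO)cc(Br)c1OC(=O)C(C)(C)C
F7 | step 6 | 2-bromo-4-(bromomethyl)-6-methoxyphenyl pivalate | COc1cc(CBr)cc(Br)c1OC(=O)C(C)(C)C
F8 | step 6 | dimethyl (2S,3R)-2-[3-(benzyloxy)-4-methoxybenzyl]-3-[3-bromo-5-methoxy-4-(pivaloyloxy)benzyl]-2-hydroxybutanedioate | COC(=O)[C@H](Cc1cc(OC)c(OC(=O)C(C)(C)C)c(Br)c1)[C@@](O)(Cc1ccc(OC)c(OCc2ccccc2)c1)C(=O)OC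
F9 | step 6 | (2S,3S)-2-[3-(benzyloxy)-4-methoxybenzyl]-3-(3-bromo-4-hydroxy-5-methoxybenzyl)butane-1,2,4-triol | OC[C@H](Cc1cc(OC)c(O)c(Br)c1)[C@@](O)(Cc1ccc(OC)c(OCc2ccccc2)c1)CO
F10 | step 6 | p-quinone methide of F9 (E/Z mixture) | OC[C@H](C=C1C=C(OC)C(=O)C(Br)=C1)[C@@](O)(Cc1ccc(OC)c(OCc2ccccc2)c1)CO
F11 | step 6 | (3S,4R,5S)-3-[3-(benzyloxy)-4-methoxybenzyl]-5-(3-bromo-4-hydroxy-5-methoxyphenyl)-4-(hydroxymethyl)oxolan-3-ol | COc1ccc(C[C@@]2(O)CO[C@H](c3cc(OC)c(O)c(Br)c3)[C@H]2CO)cc1OCc1ccccc1
F12 | step 14 | dimethyl (2S)-2-[4-(benzyloxy)-2-bromo-5-methoxybenzyl]-2-hydroxybutanedioate | COC(=O)C[C@@](O)(Cc1cc(OC)c(OCc2ccccc2)cc1Br)C(=O)OC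
F13 | step 14 | dimethyl (2S)-2-[4-(benzyloxy)-5-methoxy-2-(4,4,5,5-tetramethyl-1,3,2-dioxaborolan-2-yl)benzyl]-2-hydroxybutanedioate | COC(=O)C[C@@](O)(Cc1cc(OC)c(OCc2ccccc2)cc1B1OC(C)(C)C(C)(C)O1)C(=O)OC
F14 | step 14 | pivalate of 21 at the ring C phenol | COC(=O)C[C@@](O)(Cc1cc(OC)c(OCc2ccccc2)cc1Cc1cc(OC)c(OC(=O)C(C)(C)C)c(Br)c1)C(=O)OC
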